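## Structural features

The target (C18H14O9) is a tetracyclic depsidone. Ring A and ring B are benzene rings joined twice, by a diaryl ether oxygen and by an aryl ester, so that a seven-membered 1,4-dioxepinone lies between them. Ring B is also fused to a five-membered lactone whose sp3 carbon is a lactol (a 3-hydroxyphthalide).

Going round ring A, the substituents are OMe, H, CH3, the ester carbonyl carbon, the ether oxygen and a free OH, so the carbonyl-bearing carbon is para to the methoxy group. Ring B has no hydrogen: it carries the ether oxygen, the ester oxygen, CH3, OH, the lactone carbonyl carbon and the lactol carbon.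

The lactol carbon is the only stereocentre (R). It has no stereogenic neighbour, but it is an acylal carbon that can lose its configuration through ring–chain tautomerism with the open formyl acid. Other fragile points are the depsidone aryl ester (hydroxide, alkoxide) and the electron-rich free phenols (oxidants); the lactol is also sensitive to hydride and hydrogenolysis.

The difficulty is twofold. Ring B is hexasubstituted and sits in a diaryl ether with four ortho substituents, which makes a late aryl–oxygen coupling unattractive. The labile lactol must also be delivered as one enantiomer.

The key step uses the fact that the ester carbonyl carbon lies between the ring A carbon para to OMe and the ring B oxygen ortho to the bridging oxygen. In the open diaryl ether these two atoms face each other across the bridge, so one carbon from CO can be inserted between an aryl iodide and a phenol.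

## Logic of the disconnections

**21 to 20.** The bond cut is the acetyl C–O bond of an acetate placed on the lactol oxygen. Compound 21 cannot be made directly as one enantiomer, whereas 20 is a configurationally fixed acylal, so the stereochemical problem becomes an acylation problem. The forward step must cleave on the acetyl side only, under neutral conditions, so that the C–O bond at the stereocentre is never opened.

**20 to 19.** The same O–acetyl bond is cut and the configuration is dropped, which leads to racemic 19. The gain is a precursor with no stereochemical information. The forward step needs 19 to racemise faster than its slow enantiomer is acylated, and an acyl-transfer catalyst that reads the lactol carbon.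

**19 to 17.** The lactone C(=O)–O bond, both lactol C–O bonds and the ring A phenol O–H are traced back to a methyl ester, a diethyl acetal and a benzyl ether; 18 is the open formyl ester on the way. These three groups are inert to palladium, CO and amine. The forward step needs acid conditions that spare the depsidone ester and the ring A methyl ether, and it is placed before the stereocentre exists.

**17 to 15 and 16.** The aryl–C(=O) bond on ring A and the C(=O)–O bond to ring B are cut, which opens the seven-membered ring and removes one carbon as 16. What remains is an open diaryl ether with one C–I bond and free phenols. The forward step must insert CO faster than the aryl–palladium couples directly with the phenol, must use only the phenol ortho to the bridge, and must close the ring faster than chains form.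

**15 to 14.** No skeletal bond is cut; two hydrogens are added back at the ring B carbons that bear the aryloxy and acetal groups. This step is explicit because a malonate annulation stops at the cyclohexane-1,3-dione level, one oxidation step below the resorcinol. The forward dehydrogenation must leave the aryl iodide, benzyl ether and acetal alone.

**14 to 11 and 12.** Ring B is opened at two C–C bonds: between the acetal-bearing and ester-bearing carbons (conjugate addition), and between the methyl-bearing carbon and the adjacent carbonyl carbon derived from 12 (Claisen closure), with 13 as the open intermediate. The hexasubstituted ring falls into an acyclic enone and 12, and the diaryl ether oxygen is already present as an enol ether oxygen, so no hindered aryl–O coupling is needed. The forward step requires conjugate addition to a hindered α-aryloxy enone; the closure itself has only one six-membered option.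

**11 to 8 and 9.** The C=C bond between the aryloxy-bearing carbon and the acetal-bearing CH is cut, with 10 as the aldol on the way. The forward condensation must occur at the aryloxy-bearing methylene of 8 and not at its ethyl group.

**8 to 6 and 7.** The alkyl C–O bond is cut. The future diaryl ether bond is thus made as a simple alkylation of a phenol by a reactive α-bromo ketone.

**6 to 4.** The phenol oxygen is traced back to a formyl carbon, with aryl–C exchanged for aryl–O by way of 5. The forward step needs aryl migration from an electron-rich, doubly ortho-substituted aldehyde.

**4 to 3.** The C–I bond is cut. Iodine is placed here and not on 15 because in 3 the site para to methoxy is clearly favoured. On any ring A ether after 6, two ring A positions would compete, one para and one ortho to methoxy and each next to an ether oxygen, and in 15 the free ring B phenols would also be exposed to the iodinating agent.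

**3 to 2.** The O–benzyl bond is cut. The benzyl group keeps this oxygen apart from the one that will carry ring B.

**2 to 1.** The formyl C–C bond ortho to the hydroxyl group is cut. In 1 the para position is blocked by methyl and only one ortho position is free, so the formyl group, the later oxygen, can enter only where it is needed.

## Other disconnections considered

**Alternative 1:** The cut is the CH2–O bond of a phthalide on ring B. It leads back to the depsidone 2-methylbenzoic acid A2, in which ring B carries CO2H and an ortho CH3 and both phenols are acetates.

- **Forward step:** persulfate with a copper salt oxidises the carboxylate of A2 to a carboxyl radical. This takes a hydrogen from the ortho methyl group, and the benzylic radical is oxidised and captured by the carboxylate, giving the five-membered lactone of A1.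
- **In favour:** proximity picks one of three benzylic methyl groups without a directing group. Ring B could be built with a plain methyl group instead of an acid-labile acetal; on this point the alternative is better than the chosen plan. No lactol-level carbon is carried through the depsidone closure.
- **Against:** A1 is one oxidation level short. A second benzylic oxidation (radical bromination to the bromophthalide A3, then hydrolysis) has no proximity control and must compete with two aryl methyl groups. Persulfate also attacks electron-rich rings, and ring A remains a trioxygenated arene even as its acetate. The phenol acetates must then be removed beside the depsidone ester and the lactol.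
- **Comparison:** on structure the two plans are equal, since both reach the racemic lactol and need the same enzymatic endgame. On mechanism the chosen closed-shell palladium cycle, with one reactive C–I bond, raises fewer selectivity questions than two radical oxidations. On step economy the alternative is longer (acetylation, two oxidations, hydrolysis, deacetylation against one acid step).

**Alternative 2:** The cut is the lactone carbonyl–O bond, with the lactol C–OH temporarily replaced by C–B. It leads back to the dibenzyl depsidone aldehyde methyl ester A5.

- **Forward step:** a copper boryl complex of a chiral bisphosphine, formed from the diboron reagent A6, adds across the aldehyde with boron going to carbon. The copper alkoxide then attacks the ortho methyl ester (5-exo-trig) to give the borylphthalide A4. Stereoretentive oxidation of C–B would reveal the lactol.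
- **In favour:** this is the only plan that sets the stereocentre by catalyst control and stores it in a configurationally stable C–B bond. Either enantiomer follows from the choice of ligand antipode, which is better than the chosen plan, where the sense of the enzyme has to be found by screening. The count of stereochemical operations is equal (borylation plus oxidation against acylation plus deacylation).
- **Against:** an alkoxide base and nucleophilic copper species must coexist with the depsidone aryl ester. The aldehyde sits between two ortho substituents of a hexasubstituted ring, which is difficult for a very bulky ligand. The α-boryl alkoxide can shift boron to oxygen before it lactonises. After oxidation, two benzyl ethers must still be removed from a molecule that already holds the labile lactol; hydrogenolysis threatens its benzylic C–O bond and Lewis acids ionise it.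
- **Comparison:** the stereochemical concept is superior, but functional-group tolerance and the endgame are weaker. The chosen plan removes every protecting group before the stereocentre is set.

**Alternative 3:** The cut is the two ring B C–C bonds on either side of the ester- and acetal-bearing carbons. It leads to the ring A-bearing bis(silyloxy)diene A8 and the ynoate A9.

- **Forward step:** a [4+2] addition in which the aryloxy-bearing diene terminus bonds to the alkyne carbon β to the ester, followed by loss of methanol and desilylation, gives the diaryl ether A7 with ring B complete.
- **In favour:** ring B arrives at the aromatic oxidation level and its regiochemistry is fixed by polarisation. On both counts it is better than the chosen annulation, which needs a separate dehydrogenation and a regioselective aldol. It is also convergent.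
- **Against:** A8 must be made from a γ-aryloxy β-keto ester by two silylations, is sensitive to moisture, and has a hindered aryloxy-bearing terminus. Ring A must carry its carboxyl carbon as a benzyl ester from the start, between the methyl group and the ether oxygen, which requires a hexasubstituted benzoate building block. The chosen plan delivers that carbon last, from CO. After A7 the depsidone ring still has to be closed by ester cleavage and dehydrative lactonisation.
- **Comparison:** the separate lactonisation is classical and at least as reliable as the carbonylation, so the alternative is equal or better on that point, but it costs extra steps. Overall step economy is about equal, with the burden moved from ring B to ring A.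

Key step: step 9

Assumption: the lactol carbon of 21 keeps its configuration in neutral, aprotic solution at or below room temperature, because ring opening to the formyl acid needs acid or base catalysis; the route therefore sets this centre last and uses no acid or base after step 11.

## Route

Step 1
Reactants: 1 creosol (2-methoxy-4-methylphenol)
Product: 2 2-hydroxy-3-methoxy-5-methylbenzaldehyde
Conditions: (CH2O)n, MgCl2, Et3N, MeCN, reflux; then 1 M HCl
Reagents that add atoms: formaldehyde (as paraformaldehyde), C=O
Why: Magnesium-phenoxide-directed ortho-formylation; the phenoxide delivers formaldehyde to the only free ortho position (para is blocked by methyl) and a second formaldehyde oxidises the benzylic alkoxide by hydride transfer.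

Step 2
Reactants: 2 2-hydroxy-3-methoxy-5-methylbenzaldehyde
Product: 3 2-(benzyloxy)-3-methoxy-5-methylbenzaldehyde
Conditions: BnBr, K2CO3, DMF, 50 °C
Reagents that add atoms: benzyl bromide, BrCc1ccccc1
Why: Williamson ether synthesis; the polar solvent and gentle heating overcome the hydrogen bond between the phenol and the formyl group.

Step 3
Reactants: 3 2-(benzyloxy)-3-methoxy-5-methylbenzaldehyde
Product: 4 2-(benzyloxy)-6-iodo-3-methoxy-5-methylbenzaldehyde
Conditions: NIS, CF3CO2H (cat.), MeCN, 0 °C to rt, dark
Reagents that add atoms: N-iodosuccinimide, O=C1CCC(=O)N1I
Why: Electrophilic aromatic iodination; the site para to the in-plane methoxy group and ortho to methyl is the most activated, as in halogenation of 2,3-dialkoxybenzaldehydes, which goes para to the 3-alkoxy group. The other free site is only ortho to methoxy and para to the deactivating formyl group, and the twisted central benzyloxy group directs little.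

Step 4
Reactants: 4 2-(benzyloxy)-6-iodo-3-methoxy-5-methylbenzaldehyde
Product: 6 2-(benzyloxy)-6-iodo-3-methoxy-5-methylphenol, via aryl formate 5 (not isolated)
Conditions: mCPBA, CH2Cl2, 0 °C to rt; then K2CO3 (cat.), MeOH, rt
Reagents that add atoms: 3-chloroperoxybenzoic acid, OOC(=O)c1cccc(Cl)c1
Why: Baeyer–Villiger (Dakin-type) oxidation; the electron-rich, ortho-alkoxy aryl group migrates in the Criegee intermediate, and the formate is removed by methanolysis. The aryl iodide is not oxidised by the peracid under these neutral conditions.

Step 5
Reactants: 6 2-(benzyloxy)-6-iodo-3-methoxy-5-methylphenol, 7 1-bromobutan-2-one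
Product: 8 1-[2-(benzyloxy)-6-iodo-3-methoxy-5-methylphenoxy]butan-2-one
Conditions: K2CO3, acetone, 50 °C
Reagents that add atoms: none
Why: Williamson alkylation; an α-bromo ketone is reactive enough in SN2 for a phenoxide flanked by two ortho substituents. This makes the future diaryl ether C–O bond without any aryl–oxygen coupling.

Step 6
Reactants: 8 1-[2-(benzyloxy)-6-iodo-3-methoxy-5-methylphenoxy]butan-2-one, 9 2,2-diethoxyacetaldehyde
Product: 11 (Z)-4-[2-(benzyloxy)-6-iodo-3-methoxy-5-methylphenoxy]-6,6-diethoxyhex-4-en-3-one, via aldol adduct 10 (not isolated)
Conditions: piperidine (cat.), AcOH (cat.), 4 Å MS, toluene, 70 °C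
Reagents that add atoms: none
Why: Amine-catalysed aldol (Knoevenagel-type) condensation; the aryloxy-bearing methylene is the more acidic α-position and the aldehyde is not prone to self-condensation, and dehydration gives the conjugated enone. The alkene geometry (Z expected) is of no consequence because it disappears in ring B.

Step 7
Reactants: 11 (Z)-4-[2-(benzyloxy)-6-iodo-3-methoxy-5-methylphenoxy]-6,6-diethoxyhex-4-en-3-one, 12 dimethyl malonate
Product: 14 methyl 5-[2-(benzyloxy)-6-iodo-3-methoxy-5-methylphenoxy]-6-(diethoxymethyl)-3-methyl-2,4-dioxocyclohexane-1-carboxylate, via Michael adduct 13 (not isolated)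
Conditions: NaOMe, MeOH, reflux; then AcOH, 0 °C
Reagents that add atoms: none
Why: Michael addition followed by Claisen (Dieckmann-type) condensation, the classical route from an enone and a malonate to a cyclohexane-1,3-dione; only the ethyl-ketone carbon can close a six-membered ring, and formation of the stabilised β-diketonate drives the sequence. The new stereocentres are not controlled and are all removed in step 8.

Step 8
Reactants: 14 methyl 5-[2-(benzyloxy)-6-iodo-3-methoxy-5-methylphenoxy]-6-(diethoxymethyl)-3-methyl-2,4-dioxocyclohexane-1-carboxylate
Product: 15 methyl 3-[2-(benzyloxy)-6-iodo-3-methoxy-5-methylphenoxy]-2-(diethoxymethyl)-4,6-dihydroxy-5-methylbenzoate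
Conditions: DDQ (1.05 equiv), 1,4-dioxane, 60 °C
Reagents that add atoms: none
Why: Quinone dehydrogenation of an enolised cyclohexane-1,3-dione to a resorcinol; hydride is taken from the aryloxy-bearing ring CH, which is allylic in the enol and stabilised by oxygen, and proton loss and enolisation complete the aromatisation. The anhydrous, non-halogenating oxidant leaves the acetal, the aryl iodide and the remaining ring A C–H untouched.

Step 9
Reactants: 15 methyl 3-[2-(benzyloxy)-6-iodo-3-methoxy-5-methylphenoxy]-2-(diethoxymethyl)-4,6-dihydroxy-5-methylbenzoate, 16 carbon monoxide
Product: 17 methyl 4-(benzyloxy)-6-(diethoxymethyl)-8-hydroxy-3-methoxy-1,9-dimethyl-11-oxo-11H-dibenzo[b,e][1,4]dioxepine-7-carboxylate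
Conditions: Pd(OAc)2 (cat.), 4,5-bis(diphenylphosphino)-9,9-dimethylxanthene (cat.), Et3N (3 equiv), CO (1 atm), toluene (0.02 M), 90 °C
Reagents that add atoms: none
Why: Pd(OAc)2 is reduced in the flask to a zerovalent palladium bisphosphine complex, which inserts into the only C–I bond of 15; CO then coordinates and migrates to give an aroyl complex of divalent palladium. Et3N deprotonates the ring B phenol ortho to the bridge, which replaces iodide on the metal, and C–O reductive elimination from the resulting eight-membered acyl–palladium–aryloxide chelate releases the aryl ester and zerovalent palladium. The closest known reaction type is the intramolecular palladium-catalysed aryloxycarbonylation (carbonylative lactonisation) of aryl halides that carry a phenol, for which wide-bite-angle bisphosphines are the usual ligands at atmospheric CO pressure. The ring closed is the seven-membered dioxepinone, by one C–C and one C–O bond with CO as the one-carbon component; formally it is a 7-exo-trig attack of oxygen on the acyl carbon. No stereocentre is formed. The step needs chemoselectivity only: CO insertion must outrun direct coupling of the aryl–palladium with the same phenol (which would give a dibenzodioxin), and this is secured by the CO atmosphere and a ligand not suited to aryl ether reductive elimination. Of the two phenols only the one ortho to the bridge can reach the acyl carbon, since the other is meta to the bridge and hydrogen-bonded to the ring B ester. Dilution and the pre-organising diaryl ether disfavour chain formation, and ring B has no C–H for a competing direct arylation.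

Step 10
Reactants: 17 methyl 4-(benzyloxy)-6-(diethoxymethyl)-8-hydroxy-3-methoxy-1,9-dimethyl-11-oxo-11H-dibenzo[b,e][1,4]dioxepine-7-carboxylate
Product: 19 rac-1,4,11-trihydroxy-10-methoxy-5,8-dimethyl-1H,7H-isobenzofuro[4,5-b][1,4]benzodioxepine-3,7-dione, via formyl ester 18 (not isolated)
Conditions: BCl3, C6HMe5, CH2Cl2, −78 to −20 °C; then 2 M aq. HCl, THF, 45 °C
Reagents that add atoms: water, O
Why: Lewis-acid debenzylation with pentamethylbenzene as cation scavenger also ionises the acetal, and aqueous acid completes its hydrolysis to aldehyde 18. The aldehyde hydrate then attacks the neighbouring methyl ester (5-exo-trig lactonisation with loss of methanol), the known behaviour of 2-formylbenzoate esters. The lactol carbon forms without control, so 19 is racemic; the depsidone ester and the ring A methyl ether are stable to these conditions.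

Step 11
Reactants: 19 rac-1,4,11-trihydroxy-10-methoxy-5,8-dimethyl-1H,7H-isobenzofuro[4,5-b][1,4]benzodioxepine-3,7-dione
Product: 20 (1R)-4,11-dihydroxy-10-methoxy-5,8-dimethyl-3,7-dioxo-1H,7H-isobenzofuro[4,5-b][1,4]benzodioxepin-1-yl acetate
Conditions: immobilised lipase (Candida antarctica lipase B or Burkholderia cepacia lipase, chosen by screening for the R acetate), vinyl acetate, Et3N (cat.), toluene, 40 °C
Reagents that add atoms: vinyl acetate, C=COC(C)=O
Why: Lipase-catalysed dynamic kinetic resolution by acyl transfer from an enol ester, known for γ-hydroxybutenolide lactols; the enantiomers of 19 interconvert through the open formyl acid under amine catalysis while the enzyme acetylates one of them, and the acylal 20 no longer racemises. The configuration is set by the fit of the lactol in the active site, so the lipase of the required sense is selected by screening. Any phenol acetate formed on the side is removed in step 12.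

Step 12
Reactants: 20 (1R)-4,11-dihydroxy-10-methoxy-5,8-dimethyl-3,7-dioxo-1H,7H-isobenzofuro[4,5-b][1,4]benzodioxepin-1-yl acetate
Product: 21 (1R)-1,4,11-trihydroxy-10-methoxy-5,8-dimethyl-1H,7H-isobenzofuro[4,5-b][1,4]benzodioxepine-3,7-dione
Conditions: the lipase of step 11, n-BuOH, dry MTBE, 20 °C; filter, evaporate cold
Reagents that add atoms: none
Why: Lipase-catalysed alcoholysis (transesterification), known for acyloxybutenolides; the active-site serine attacks the acetyl carbonyl, so the C–O bond at the stereocentre is not broken and the configuration is retained. Compound 20 is the enantiomer this enzyme made and therefore its fast substrate in the reverse direction. No acid or base is present, which is what the lactol needs to keep its configuration.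

## Compound list

1 | creosol (2-methoxy-4-methylphenol) | COc1cc(C)ccc1O | starting material
2 | 2-hydroxy-3-methoxy-5-methylbenzaldehyde | COc1cc(C)cc(C=O)c1O | intermediate
3 | 2-(benzyloxy)-3-methoxy-5-methylbenzaldehyde | COc1cc(C)cc(C=O)c1OCc1ccccc1 | intermediate
4 | 2-(benzyloxy)-6-iodo-3-methoxy-5-methylbenzaldehyde | COc1cc(C)c(I)c(C=O)c1OCc1ccccc1 | intermediate
5 | 2-(benzyloxy)-6-iodo-3-methoxy-5-methylphenyl formate (not isolated) | COc1cc(C)c(I)c(OC=O)c1OCc1ccccc1 | intermediate
6 | 2-(benzyloxy)-6-iodo-3-methoxy-5-methylphenol | COc1cc(C)c(I)c(O)c1OCc1ccccc1 | intermediate
7 | 1-bromobutan-2-one | CCC(=O)CBr | starting material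
8 | 1-[2-(benzyloxy)-6-iodo-3-methoxy-5-methylphenoxy]butan-2-one | CCC(=O)COc1c(I)c(C)cc(OC)c1OCc1ccccc1 | intermediate
9 | 2,2-diethoxyacetaldehyde | CCOC(OCC)C=O | starting material
10 | 4-[2-(benzyloxy)-6-iodo-3-methoxy-5-methylphenoxy]-6,6-diethoxy-5-hydroxyhexan-3-one (mixture of diastereomers, not isolated) | CCC(=O)C(Oc1c(I)c(C)cc(OC)c1OCc1ccccc1)C(O)C(OCC)OCC | intermediate
11 | (Z)-4-[2-(benzyloxy)-6-iodo-3-methoxy-5-methylphenoxy]-6,6-diethoxyhex-4-en-3-one | CCC(=O)/C(Oc1c(I)c(C)cc(OC)c1OCc1ccccc1)=C/C(OCC)OCC | intermediate
12 | dimethyl malonate | COC(=O)CC(=O)OC | starting material
13 | dimethyl 2-{2-[2-(benzyloxy)-6-iodo-3-methoxy-5-methylphenoxy]-1-(diethoxymethyl)-3-oxopentyl}malonate (mixture of diastereomers, not isolated) | CCC(=O)C(Oc1c(I)c(C)cc(OC)c1OCc1ccccc1)C(C(OCC)OCC)C(C(=O)OC)C(=O)OC | intermediate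
14 | methyl 5-[2-(benzyloxy)-6-iodo-3-methoxy-5-methylphenoxy]-6-(diethoxymethyl)-3-methyl-2,4-dioxocyclohexane-1-carboxylate (mixture of diastereomers and keto–enol tautomers) | COC(=O)C1C(=O)C(C)C(=O)C(Oc2c(I)c(C)cc(OC)c2OCc2ccccc2)C1C(OCC)OCC | intermediate
15 | methyl 3-[2-(benzyloxy)-6-iodo-3-methoxy-5-methylphenoxy]-2-(diethoxymethyl)-4,6-dihydroxy-5-methylbenzoate | COc1cc(C)c(I)c(Oc2c(O)c(C)c(O)c(C(=O)OC)c2C(OCC)OCC)c1OCc1ccccc1 | intermediate
16 | carbon monoxide | [C-]#[O+] | starting material
17 | methyl 4-(benzyloxy)-6-(diethoxymethyl)-8-hydroxy-3-methoxy-1,9-dimethyl-11-oxo-11H-dibenzo[b,e][1,4]dioxepine-7-carboxylate | COc1cc(C)c2c(c1OCc1ccccc1)Oc1c(c(C)c(O)c(C(=O)OC)c1C(OCC)OCC)OC2=O | intermediate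
18 | methyl 6-formyl-4,8-dihydroxy-3-methoxy-1,9-dimethyl-11-oxo-11H-dibenzo[b,e][1,4]dioxepine-7-carboxylate (not isolated) | COc1cc(C)c2c(c1O)Oc1c(c(C)c(O)c(C(=O)OC)c1C=O)OC2=O | intermediate
19 | rac-1,4,11-trihydroxy-10-methoxy-5,8-dimethyl-1H,7H-isobenzofuro[4,5-b][1,4]benzodioxepine-3,7-dione (racemic lactol) | COc1cc(C)c2c(c1O)Oc1c(c(C)c(O)c3c1C(O)OC3=O)OC2=O | intermediate
20 | (1R)-4,11-dihydroxy-10-methoxy-5,8-dimethyl-3,7-dioxo-1H,7H-isobenzofuro[4,5-b][1,4]benzodioxepin-1-yl acetate | COc1cc(C)c2c(c1O)Oc1c(c(C)c(O)c3c1[C@H](OC(C)=O)OC3=O)OC2=O | intermediate
21 | (1R)-1,4,11-trihydroxy-10-methoxy-5,8-dimethyl-1H,7H-isobenzofuro[4,5-b][1,4]benzodioxepine-3,7-dione | COc1cc(C)c2c(c1O)Oc1c(c(C)c(O)c3c1[C@H](O)OC3=O)OC2=O | target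

## Step count and least certain steps

Total step count: 12. Longest linear sequence: 12 steps (from 1 to 21; the route is linear).

**Step 9 (key step).** The aryl iodide is flanked on both sides, so the catalyst may be slow to insert and reductive deiodination may compete. The aroyl palladium may also be captured between molecules instead of closing the seven-membered ring, and chelation by the ring B phenoxide and ester may hold the metal back. The fallback separates carbonylation from ring closure. From 15, the same palladium system under CO with water as external nucleophile (aqueous DMF, Et3N) should give the seco acid F1. Dehydrative lactonisation of F1 with a carbodiimide (EDC·HCl, DMAP, CH2Cl2, high dilution), the classical depsidone closure, then uses the only phenol that can reach and returns to the route at 17.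

**Step 7.** Conjugate addition to a hindered enone whose double bond carries a donor oxygen may be slow. Methoxide addition or cleavage of the enone may then take over before the Claisen closure pulls the equilibrium. The fallback reverses the roles of the partners. From 8, 9 and 12: Knoevenagel condensation of 9 with 12 (piperidine, AcOH, toluene, 4 Å MS) gives dimethyl 2-(2,2-diethoxyethylidene)malonate F2, a much stronger acceptor. The enolate of 8 at its more acidic aryloxy-bearing carbon (NaOMe, MeOH) adds to F2 to give 13, which closes as before; this returns to the route at 14.

**Step 8.** Hydride abstraction may fail on the electron-poor enol, or the oxidant may go on to attack the electron-rich hydroquinone-type product or a benzylic position. The fallback replaces hydride abstraction by an ionic selenoxide elimination. From 14, the dianion (LiN(SiMe3)2, 2.2 equiv, THF, −78 °C) is selenenylated with PhSeBr at the ester-bearing carbon to give the selenide F3. Oxidation (H2O2, pyridine, CH2Cl2, 0 °C) and syn-elimination towards the acetal-bearing carbon, then enolisation, return to the route at 15.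

**Step 6.** Enolisation on the ethyl side would give the regioisomeric enone, and dehydration of the aldol may be incomplete. The fallback fixes the site of C–C bond formation with phosphorus. It sets out from 6 and replaces steps 5 and 6. Diazo transfer to commercial diethyl (2-oxobutyl)phosphonate gives diethyl (1-diazo-2-oxobutyl)phosphonate F4. Rh2(OAc)4-catalysed O–H insertion of 6 gives the α-aryloxy β-keto phosphonate F5. Horner–Wadsworth–Emmons olefination with 9 (LiCl, DBU, MeCN) returns to the route at 11, as either alkene isomer.

**Step 11.** The enzyme may not accept a lactol whose carbon is flanked by the aryloxy-bearing ring carbon, it may prefer the wrong enantiomer, or racemisation of 19 may be too slow for a dynamic process. The fallback uses a small-molecule acyl-transfer catalyst available in both mirror-image forms. From 19, a chiral isothiourea Lewis base with acetic anhydride and i-Pr2NEt in CHCl3 effects an acylative dynamic kinetic resolution of the lactol, with the amine base driving racemisation. It returns to the route at 20 and makes no new compound.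

**Step 12.** The enzyme may be slow on the hindered acylal, and the free lactol may lose configuration by ring opening during a long reaction or on isolation. The fallback is physical separation instead of chemical deacylation. From 19, preparative chromatography on a chiral stationary phase with a neutral, aprotic eluent at low temperature returns to the route at 21 and makes no new compound. It does not remove the configurational lability itself, which is why the final product should be kept cold, neutral and dry.

## Further compounds

F1 | step 9 | 3-(benzyloxy)-2-[6-(diethoxymethyl)-2,4-dihydroxy-5-(methoxycarbonyl)-3-methylphenoxy]-4-methoxy-6-methylbenzoic acid | COc1cc(C)c(C(O)=O)c(Oc2c(O)c(C)c(O)c(C(=O)OC)c2C(OCC)OCC)c1OCc1ccccc1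
F2 | step 7 | dimethyl 2-(2,2-diethoxyethylidene)malonate | COC(=O)C(=CC(OCC)OCC)C(=O)OC
F3 | step 8 | methyl 5-[2-(benzyloxy)-6-iodo-3-methoxy-5-methylphenoxy]-6-(diethoxymethyl)-3-methyl-2,4-dioxo-1-(phenylselanyl)cyclohexane-1-carboxylate (mixture of diastereomers) | COC(=O)C1([Se]c2ccccc2)C(=O)C(C)C(=O)C(Oc2c(I)c(C)cc(OC)c2OCc2ccccc2)C1C(OCC)OCC
F4 | step 6 | diethyl (1-diazo-2-oxobutyl)phosphonate | CCC(=O)C(=[N+]=[N-])P(=O)(OCC)OCC
F5 | step 6 | diethyl {1-[2-(benzyloxy)-6-iodo-3-methoxy-5-methylphenoxy]-2-oxobutyl}phosphonate (racemic) | CCC(=O)C(Oc1c(I)c(C)cc(OC)c1OCc1ccccc1)P(=O)(OCC)OCC
F0 | step 11 | none | none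
F0 | step 12 | none | none
A1 | alternative 1 | diacetyl depsidone phthalide | COc1cc(C)c2c(c1OC(C)=O)Oc1c(c(C)c(OC(C)=O)c3c1COC3=O)OC2=O
A2 | alternative 1 | diacetyl depsidone 2-methylbenzoic acid | COc1cc(C)c2c(c1OC(C)=O)Oc1c(c(C)c(OC(C)=O)c(C(O)=O)c1C)OC2=O
A3 | alternative 1 | diacetyl depsidone 3-bromophthalide (racemic) | COc1cc(C)c2c(c1OC(C)=O)Oc1c(c(C)c(OC(C)=O)c3c1C(Br)OC3=O)OC2=O
A4 | alternative 2 | dibenzyl depsidone (S)-3-borylphthalide | COc1cc(C)c2c(c1OCc1ccccc1)Oc1c(c(C)c(OCc3ccccc3)c3c1[C@H](B4OC(C)(C)C(C)(C)O4)OC3=O)OC2=O
A5 | alternative 2 | dibenzyl depsidone aldehyde methyl ester | COc1cc(C)c2c(c1OCc1ccccc1)Oc1c(c(C)c(OCc3ccccc3)c(C(=O)OC)c1C=O)OC2=O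
A6 | alternative 2 | bis(pinacolato)diboron | CC1(C)OB(OC1(C)C)B1OC(C)(C)C(C)(C)O1
A7 | alternative 3 | diaryl ether with complete ring B and ring A benzyl ester | COc1cc(C)c(C(=O)OCc2ccccc2)c(Oc2c(O)c(C)c(O)c(C(=O)OC)c2C(OCC)OCC)c1OCc1ccccc1
A8 | alternative 3 | ring A-bearing 4-aryloxy-1-methoxy-2-methyl-1,3-bis(trimethylsilyloxy)buta-1,3-diene | COC(O[Si](C)(C)C)=C(C)C(O[Si](C)(C)C)=COc1c(C(=O)OCc2ccccc2)c(C)cc(OC)c1OCc1ccccc1
A9 | alternative 3 | methyl 4,4-diethoxybut-2-ynoate | CCOC(OCC)C#CC(=O)OC
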